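(All constants are made up; the rest is arithmetic.)

Late in the run E.L and X swap with a relaxation half-life of 1.89 min, far shorter than the 3.0 h run, while E.L drains to D by step 5 alone with a half-life of 4.5 h. So you can reckon the late hours once you have one number from the early minutes: how much of the G is captured.

G 0.058 M; Z 17 mM (held); time 3.0 h

    Z ⇌ L, rate k1*(csat - [L]) (k1 = 0.421 min⁻¹, csat = 17 mM)
    E + L → E.L (k2 = 139 L mol⁻¹ min⁻¹)
    E → Q (k3 = 0.923 min⁻¹)
    G ⇌ E, rate k4*(cs4 - [E]) while solid is left; crystals form when [E] > cs4 (cs4 = 45 mM, k4 = 0.110 min⁻¹)
    E.L → D (k5 = 0.00256 min⁻¹)
    E.L ⇌ X (K6 = 0.456, k6 = 0.115 min⁻¹)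

- E.L at 3.0 h, in percent of the G charged
- concentration of L in solution at 50 min, in percent of saturation
- the change that raises the amount of E.L at 3.0 h, in percent of the G charged most ("none" if none brings more than 2 percentage points) (spring / autumn / noon / midnight / none)
- amount of E.L at 3.0 h, in percent of the G charged, after autumn

- spring: doubling the solubility in step 4, all else as stated
- autumn: doubling the saturation concentration of Z, all else as stated
- noon: doubling the transfer coefficient of step 1, all else as stated
- midnight: doubling the dissolution coefficient of step 4, all else as stated

- given per volume of solution although it is solid: G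
- at the start none of L is dissolved
- at the start none of G is in solution
- run time (flask): 3.0 h

Freeze what moves fast. While G dissolves, let L and E stand still: the crossing from Z supplies what capture takes, and dissolution supplies what capture and loss to Q take. These balances give L* = 10.2 mM and E* = 2.02 mM. With L frozen, capture is pseudo-first-order in E, at 1.42 min⁻¹, against loss to Q at 0.923 min⁻¹. The first over their sum is 60.6%; call it the capture share φ, the fraction of E that L catches.

That is the way through E. Now go through L. Capture runs at 2.86 mM min⁻¹, and G lasts 12.3 min. But L starts empty and needs about 1.42 min to fill, so I count capture for the remaining time and add φ of the E still standing at the end. This gives 55.6%.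

The two ways part by 5.0 percentage points. The first one cheats: it holds L at L* from the first moment, when none is dissolved. I commit to the second.

A fraction 0.687 of the captured pool is E.L, and the pool drains at 0.00176 min⁻¹ after G ends, so I reckon y = 28.5%. After G ends, L climbs back at rate 0.421 min⁻¹, and 2.38 min is much shorter than the 37.7 min left before the reading, so I expect saturation at 50 min.

Noon leaves L below 17 mM, which holds φ under 71.9%. Autumn lifts that ceiling. Spring and midnight each raise the inflow of E into an empty solution to 9.90 mM min⁻¹, above the top supply of L of 7.16 mM min⁻¹, so I expect a lower L*. I pick autumn.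

The forecast, which begins “Dissolved E stays at about 2 mM”, gives y = 28.9% (27.5% to 30.3%), sat = 100%, best = autumn and yb = 37.9% (36.3% to 39.5%). Its y stands slightly above my 28.5%.

The flask gives y = 29.0%, sat = >99.9% and best = autumn. Q stands at 42.5% after 0.300 h and still at 42.5% after 3.00 h. Now double csat in the balances: L* becomes 24.9 mM and φ becomes 79.0%. Scaling 29.0% by the ratio of the two shares gives 37.8%. The autumn flask reads 37.9%, a gain of 8.9 points.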